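**Retrosynthetic overview**

1. Eudesmane numbering is used: ring A = C1–C2–C3–C4–C5–C10, ring B = C5–C6–C7–C8–C9–C10, C14 on C10, C15 on C4, C11 (with C12, C13) on C7. The C11–OOH group and the C6=C7 bond are made last and together, by a biomimetic Schenck ene reaction of singlet oxygen on the 7(11)-en-8-one 19; the angelate is put on the C3 hydroxyl one step earlier.
2. The 3β,4α-diol goes back to the C3=C4(C15) alkene 13 (α-face dihydroxylation, C3 oxidation, axial hydride delivery). The C7 isopropylidene goes back to an acetone aldol on the ring B silyl enol ether 8, and C15 enters through the C4 enol triflate 7.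
3. Key disconnection: ring B is cut at C9–C10 and C5–C6 by a catalytic enantioselective Diels–Alder reaction between 3-methylcyclohex-2-en-1-one 3 (ring A with C4 as ketone, C5=C10 as dienophile) and the 2-silyloxybuta-1,3-diene 2 (C6=C7–C8(OSi)=C9).
4. Feature that allows it: ring B is a cyclohexanone whose carbonyl carbon C8 stands 1,4 to C5, C5 bears the oxygenated ring A carbon C4, and C10 bears the angular methyl C14. With C4 raised to a ketone this is the retron of a 2-oxydiene plus β-methyl enone cycloaddition, and the same ketone later lets C5 be equilibrated to the trans ring fusion.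
5. Ring order: ring A is bought as 3, ring B is closed in step 2, and no other ring is formed.

Key step: step 2

Assumption on the chemistry: the (S)-oxazaborolidine is assumed to deliver the diene to the Si face at C10, as the α-C–H···O binding model for 2-cycloalkenones suggests; the (R)-catalyst is equally accessible and would be used if the sense proved opposite.

**Route**

Step 1
Reactants: 1 but-3-en-2-one
Product: 2 2-[(triisopropylsilyl)oxy]buta-1,3-diene
Conditions: iPr3SiOTf, Et3N, Et2O, 0 → 25 °C
Reagents that add atoms: triisopropylsilyl trifluoromethanesulfonate CC(C)[Si](OS(=O)(=O)C(F)(F)F)(C(C)C)C(C)C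
Why: Soft enolisation of the methyl ketone with a silyl triflate and Et3N can only take place on the CH3 side, so O-silylation gives the 2-silyloxy diene directly (silyl enol ether formation) and no stereocentre is formed.

Step 2
Reactants: 3 3-methylcyclohex-2-en-1-one; 2 2-[(triisopropylsilyl)oxy]buta-1,3-diene
Product: 4 (4aR,8aS)-4a-methyl-6-[(triisopropylsilyl)oxy]-3,4,4a,5,8,8a-hexahydronaphthalen-1(2H)-one (cis-fused: H on C5 and CH3 on C10 both β; 5S,10R in eudesmane numbering)
Conditions: (S)-3,3-diphenyl-1-(2-methylphenyl)tetrahydro-1H,3H-pyrrolo[1,2-c][1,3,2]oxazaborole (20 mol%), AlBr3 (16 mol%), CH2Cl2, −40 °C; Et3N quench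
Reagents that add atoms: none
Why: Proposed new method: the AlBr3-activated chiral oxazaborolidine binds the C4 carbonyl of 3 on the lone pair syn to the C5–H, lowers the LUMO and lets the electron-rich diene add in a concerted, asynchronous [4+2] cycloaddition in which the C9–C10 bond leads, because the largest HOMO coefficient of 2 lies on the CH2 next to the silyloxy carbon and the largest LUMO coefficient of the bound enone lies on the methyl-bearing β-carbon. The closest known reaction types are the oxazaborolidinium-catalysed enantioselective Diels–Alder reaction of 2-silyloxybuta-1,3-dienes with 2-cycloalkenones and with the methyl-bearing C=C of quinones, and the achiral AlBr3/AlMe3-promoted Diels–Alder reaction of 3-methylcyclohexenone with 2-silyloxydienes; new is the union of a β,β-disubstituted cycloalkenone with enantiocontrol. Ring B is closed as a six-membered ring by a suprafacial π4s+π2s cycloaddition (if the reaction went stepwise, by Mukaiyama–Michael addition followed by 6-endo-trig closure of the enolate onto the silyloxyallyl cation), so H on C5 and CH3 on C10 must end up cis. The quaternary stereocentre C10 is set by the catalyst, whose aryl group shields one face of the C5=C10 bond so that the diene adds to the Si face at C10, and C5 follows from the suprafacial addition. The step needs para regioselectivity (silyloxy carbon C8 1,4 to C5), secured by the matched polarisation of enone and 2-oxydiene, and it meets no competing dienophile because C5=C10 is the only electron-poor double bond of 3.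

Step 3
Reactants: 4 (4aR,8aS)-4a-methyl-6-[(triisopropylsilyl)oxy]-3,4,4a,5,8,8a-hexahydronaphthalen-1(2H)-one
Product: 5 (4aR,8aR)-4a-methyl-6-[(triisopropylsilyl)oxy]-3,4,4a,5,8,8a-hexahydronaphthalen-1(2H)-one (trans-fused: 5α-H, 10β-CH3)
Conditions: DBU, toluene, 80 °C
Reagents that add atoms: none
Why: Reversible enolisation towards C5 equilibrates the ring fusion, and the trans-decalone should predominate because its axial C10 methyl group meets only two syn-axial hydrogens (C4 and C8 are trigonal) while the cis isomer keeps its extra gauche interactions, so C5 is set under thermodynamic control by protonation anti to the C10 methyl group (base-mediated α-epimerisation).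

Step 4
Reactants: 5 (4aR,8aR)-4a-methyl-6-[(triisopropylsilyl)oxy]-3,4,4a,5,8,8a-hexahydronaphthalen-1(2H)-one
Product: 7 (4aR,8aR)-4a-methyl-6-[(triisopropylsilyl)oxy]-3,4,4a,5,8,8a-hexahydronaphthalen-1-yl trifluoromethanesulfonate, via lithium enolate 6 (not isolated)
Conditions: LiN(iPr)2, THF, −78 °C; PhNTf2, −78 → 0 °C
Reagents that add atoms: N-phenylbis(trifluoromethanesulfonimide) O=S(=O)(N(c1ccccc1)S(=O)(=O)C(F)(F)F)C(F)(F)F
Why: LiN(iPr)2 removes a proton kinetically from the C3 methylene rather than from the hindered C5 methine, and O-sulfonylation of the lithium enolate with PhNTf2 fixes the double bond at C3=C4 (regioselective enol triflate formation) without touching a stereocentre.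

Step 5
Reactants: 7 (4aR,8aR)-4a-methyl-6-[(triisopropylsilyl)oxy]-3,4,4a,5,8,8a-hexahydronaphthalen-1-yl trifluoromethanesulfonate
Product: 8 triisopropyl{[(4aR,8aR)-5,8a-dimethyl-1,4,4a,7,8,8a-hexahydronaphthalen-2-yl]oxy}silane (C3=C4 alkene carrying C15, C7=C8 silyl enol ether)
Conditions: MeMgBr, Fe(acac)3 (5 mol%), THF–N-methylpyrrolidone, −20 °C
Reagents that add atoms: methylmagnesium bromide C[Mg]Br
Why: Iron-catalysed Kumada-type cross-coupling of an alkenyl triflate with MeMgBr replaces the triflate by the C15 methyl group with retention of the C3=C4 position, and the silyl enol ether offers no electrophilic site to the Grignard reagent.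

Step 6
Reactants: 8 triisopropyl{[(4aR,8aR)-5,8a-dimethyl-1,4,4a,7,8,8a-hexahydronaphthalen-2-yl]oxy}silane; 9 propan-2-one
Product: 11 (4aR,8aR)-3-(2-hydroxypropan-2-yl)-5,8a-dimethyl-3,4,4a,7,8,8a-hexahydronaphthalen-2(1H)-one (11-hydroxy-5α-eudesm-3-en-8-one as a mixture of C7 epimers), via trichlorotitanium aldolate 10 (not isolated)
Conditions: TiCl4, CH2Cl2, −78 °C; aq NaHCO3
Reagents that add atoms: none
Why: TiCl4 activates acetone for attack by the only nucleophilic enol ether carbon, C7, so the regiochemistry fixed in the cycloaddition is transferred to the new C7–C11 bond (Mukaiyama aldol addition), and the configuration at C7 is of no consequence because step 7 removes it.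

Step 7
Reactants: 11 (4aR,8aR)-3-(2-hydroxypropan-2-yl)-5,8a-dimethyl-3,4,4a,7,8,8a-hexahydronaphthalen-2(1H)-one
Product: 13 (4aR,8aR)-5,8a-dimethyl-3-(propan-2-ylidene)-3,4,4a,7,8,8a-hexahydronaphthalen-2(1H)-one (5α-eudesma-3,7(11)-dien-8-one), via tertiary methanesulfonate 12 (not isolated)
Conditions: MsCl, Et3N, CH2Cl2, 0 °C; then DBU, 25 °C
Reagents that add atoms: none
Why: Mesylation of the tertiary alcohol and base-induced E1cB elimination through the C8 enolate give the conjugated tetrasubstituted C7=C11 enone, the thermodynamically favoured isomer (aldol dehydration), and the stereocentre at C7 disappears.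

Step 8
Reactants: 13 (4aR,8aR)-5,8a-dimethyl-3-(propan-2-ylidene)-3,4,4a,7,8,8a-hexahydronaphthalen-2(1H)-one
Product: 14 (4aR,5S,6R,8aR)-5,6-dihydroxy-5,8a-dimethyl-3-(propan-2-ylidene)-3,4,4a,5,6,7,8,8a-octahydronaphthalen-2(1H)-one (3α,4α-dihydroxy-5α-eudesm-7(11)-en-8-one)
Conditions: OsO4 (2 mol%), N-methylmorpholine N-oxide, acetone–H2O, 25 °C
Reagents that add atoms: OsO4 O=[Os](=O)(=O)=O (oxygen carrier), N-methylmorpholine N-oxide C[N+]1([O-])CCOCC1, water O
Why: OsO4 adds suprafacially to the electron-rich trisubstituted C3=C4 bond from the α face, anti to the axial C10 methyl group that stands 1,3 to C4, which sets C4 (α-OH, β-CH3) and C3 (α-OH), while the electron-poor tetrasubstituted enone is left untouched (catalytic syn-dihydroxylation).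

Step 9
Reactants: 14 (4aR,5S,6R,8aR)-5,6-dihydroxy-5,8a-dimethyl-3-(propan-2-ylidene)-3,4,4a,5,6,7,8,8a-octahydronaphthalen-2(1H)-one
Product: 15 (4aR,5S,8aR)-5-hydroxy-5,8a-dimethyl-3-(propan-2-ylidene)-3,4,4a,7,8,8a-hexahydronaphthalene-2,6(1H,5H)-dione (4α-hydroxy-5α-eudesm-7(11)-ene-3,8-dione)
Conditions: IBX (1.5 equiv), DMSO, 25 °C
Reagents that add atoms: none
Why: IBX oxidises the secondary C3 alcohol, cannot oxidise the tertiary C4 alcohol and does not cleave 1,2-diols, so the C4 stereocentre is kept (IBX oxidation of a diol to an α-ketol).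

Step 10
Reactants: 15 (4aR,5S,8aR)-5-hydroxy-5,8a-dimethyl-3-(propan-2-ylidene)-3,4,4a,7,8,8a-hexahydronaphthalene-2,6(1H,5H)-dione
Product: 16 (4aR,5S,6S,8aR)-5,6-dihydroxy-5,8a-dimethyl-3-(propan-2-ylidene)-3,4,4a,5,6,7,8,8a-octahydronaphthalen-2(1H)-one (3β,4α-dihydroxy-5α-eudesm-7(11)-en-8-one)
Conditions: NaBH4, MeOH–CH2Cl2 (1:1), −78 °C
Reagents that add atoms: none
Why: Borohydride attacks the C3 ketone axially from the α face because the equatorial approach is blocked by the axial methyl groups on C4 and C10, which gives the equatorial 3β-alcohol, and at −78 °C the saturated α-hydroxy ketone should be reduced much faster than the hindered conjugated C8 ketone (diastereoselective and chemoselective NaBH4 reduction).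

Step 11
Reactants: 16 (4aR,5S,6S,8aR)-5,6-dihydroxy-5,8a-dimethyl-3-(propan-2-ylidene)-3,4,4a,5,6,7,8,8a-octahydronaphthalen-2(1H)-one; 17 angelic acid ((Z)-2-methylbut-2-enoic acid)
Product: 19 3β-angeloyloxy-4α-hydroxy-5α-eudesm-7(11)-en-8-one (3S,4S,5R,10R), via mixed anhydride 18 (not isolated)
Conditions: 17, 2,4,6-trichlorobenzoyl chloride, Et3N, toluene, 25 °C; then 16, toluene, 80 °C (no DMAP)
Reagents that add atoms: none
Why: The alcohol attacks the mixed anhydride at the unhindered angeloyl carbonyl, only the secondary equatorial 3β-hydroxyl reacts while the tertiary 4α-hydroxyl is inert, and leaving out a nucleophilic catalyst avoids the addition–elimination that would isomerise the Z double bond to the tiglate (Yamaguchi esterification), so C3 keeps its configuration.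

Step 12
Reactants: 19 3β-angeloyloxy-4α-hydroxy-5α-eudesm-7(11)-en-8-one
Product: 20 3β-angeloyloxy-4α-hydroxy-11-hydroperoxy-5α-eudesm-6-en-8-one (3S,4S,5R,10R; CNP0161122.1)
Conditions: O2, 5,10,15,20-tetraphenylporphyrin (1 mol%), visible light, CH2Cl2, 0 °C
Reagents that add atoms: dioxygen O=O
Why: Singlet oxygen should undergo a Schenck ene reaction with the s-cis tetrasubstituted enone with the geminal regioselectivity typical of α,β-unsaturated carbonyl compounds, bonding oxygen to the β-carbon C11 and removing an allylic hydrogen from C6 (the CH2 geminal to the carbonyl on the double bond), which moves the double bond to C6=C7 in conjugation with C8=O, while C11 is not stereogenic and the electron-poor trisubstituted angelate alkene should react far more slowly.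

**Compound list**

1 | but-3-en-2-one | CC(=O)C=C | starting material
2 | 2-[(triisopropylsilyl)oxy]buta-1,3-diene | C=CC(=C)O[Si](C(C)C)(C(C)C)C(C)C | intermediate
3 | 3-methylcyclohex-2-en-1-one | CC1=CC(=O)CCC1 | starting material
4 | (4aR,8aS)-4a-methyl-6-[(triisopropylsilyl)oxy]-3,4,4a,5,8,8a-hexahydronaphthalen-1(2H)-one (cis-fused) | C1CC[C@]2(C)CC(O[Si](C(C)C)(C(C)C)C(C)C)=CC[C@@H]2C1=O | intermediate
5 | (4aR,8aR)-4a-methyl-6-[(triisopropylsilyl)oxy]-3,4,4a,5,8,8a-hexahydronaphthalen-1(2H)-one (trans-fused) | C1CC[C@]2(C)CC(O[Si](C(C)C)(C(C)C)C(C)C)=CC[C@H]2C1=O | intermediate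
6 | lithium enolate of 5 (C3=C4–OLi) | C=1CC[C@]2(C)CC(O[Si](C(C)C)(C(C)C)C(C)C)=CC[C@H]2C=1O[Li] | intermediate
7 | (4aR,8aR)-4a-methyl-6-[(triisopropylsilyl)oxy]-3,4,4a,5,8,8a-hexahydronaphthalen-1-yl trifluoromethanesulfonate | C=1CC[C@]2(C)CC(O[Si](C(C)C)(C(C)C)C(C)C)=CC[C@H]2C=1OS(=O)(=O)C(F)(F)F | intermediate
8 | triisopropyl{[(4aR,8aR)-5,8a-dimethyl-1,4,4a,7,8,8a-hexahydronaphthalen-2-yl]oxy}silane | C=1CC[C@]2(C)CC(O[Si](C(C)C)(C(C)C)C(C)C)=CC[C@H]2C=1C | intermediate
9 | propan-2-one (acetone) | CC(C)=O | starting material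
10 | trichlorotitanium aldolate of 11 | C=1CC[C@]2(C)CC(=O)C(C(C)(C)O[Ti](Cl)(Cl)Cl)C[C@H]2C=1C | intermediate
11 | (4aR,8aR)-3-(2-hydroxypropan-2-yl)-5,8a-dimethyl-3,4,4a,7,8,8a-hexahydronaphthalen-2(1H)-one (C7 epimers) | C=1CC[C@]2(C)CC(=O)C(C(C)(C)O)C[C@H]2C=1C | intermediate
12 | tertiary methanesulfonate of 11 | C=1CC[C@]2(C)CC(=O)C(C(C)(C)OS(C)(=O)=O)C[C@H]2C=1C | intermediate
13 | (4aR,8aR)-5,8a-dimethyl-3-(propan-2-ylidene)-3,4,4a,7,8,8a-hexahydronaphthalen-2(1H)-one (5α-eudesma-3,7(11)-dien-8-one) | C=1CC[C@]2(C)CC(=O)C(=C(C)C)C[C@H]2C=1C | intermediate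
14 | (4aR,5S,6R,8aR)-5,6-dihydroxy-5,8a-dimethyl-3-(propan-2-ylidene)-3,4,4a,5,6,7,8,8a-octahydronaphthalen-2(1H)-one (3α,4α-diol) | O[C@@H]1CC[C@]2(C)CC(=O)C(=C(C)C)C[C@H]2[C@]1(C)O | intermediate
15 | (4aR,5S,8aR)-5-hydroxy-5,8a-dimethyl-3-(propan-2-ylidene)-3,4,4a,7,8,8a-hexahydronaphthalene-2,6(1H,5H)-dione | O=C1CC[C@]2(C)CC(=O)C(=C(C)C)C[C@H]2[C@]1(C)O | intermediate
16 | (4aR,5S,6S,8aR)-5,6-dihydroxy-5,8a-dimethyl-3-(propan-2-ylidene)-3,4,4a,5,6,7,8,8a-octahydronaphthalen-2(1H)-one (3β,4α-diol) | O[C@H]1CC[C@]2(C)CC(=O)C(=C(C)C)C[C@H]2[C@]1(C)O | intermediate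
17 | angelic acid, (Z)-2-methylbut-2-enoic acid | C/C=C(/C)C(=O)O | starting material
18 | (Z)-2-methylbut-2-enoic 2,4,6-trichlorobenzoic anhydride | C/C=C(/C)C(=O)OC(=O)c1c(Cl)cc(Cl)cc1Cl | intermediate
19 | 3β-angeloyloxy-4α-hydroxy-5α-eudesm-7(11)-en-8-one (3S,4S,5R,10R) | C/C=C(/C)C(=O)O[C@H]1CC[C@]2(C)CC(=O)C(=C(C)C)C[C@H]2[C@]1(C)O | intermediate
20 | 3β-angeloyloxy-4α-hydroxy-11-hydroperoxy-5α-eudesm-6-en-8-one (3S,4S,5R,10R) | C/C=C(/C)C(=O)O[C@H]1CC[C@]2(C)CC(=O)C(C(C)(C)OO)=C[C@H]2[C@]1(C)O | target

**Step count and risks**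

Total step count: 12. Longest linear sequence: 12 steps (1 → 2 → 4 → … → 20); 11 steps counted from 3.

Steps most likely to fail:

Step 2 (proposed new method). The hindered β,β-disubstituted enone may be activated too weakly by the chiral Lewis acid, so that conversion stalls or an unselective background cycloaddition erodes the enantiomeric purity. Fallback with known chemistry, setting out from 3 and 2: the cycloaddition is run with the achiral mixed Lewis acid AlBr3/AlMe3 (10:1, toluene–CH2Cl2, −5 °C), a combination established for 3-methylcyclohexenone and 2-silyloxydienes. This gives 4 together with its enantiomer (4aS,8aR)-4a-methyl-6-[(triisopropylsilyl)oxy]-3,4,4a,5,8,8a-hexahydronaphthalen-1(2H)-one F1 as the second component of the racemate. Equilibration of 4 and F1 with DBU as in step 3 gives 5 together with its enantiomer (4aS,8aS)-4a-methyl-6-[(triisopropylsilyl)oxy]-3,4,4a,5,8,8a-hexahydronaphthalen-1(2H)-one F2 as a racemic trans-decalone. Lithiated (S)-N,S-dimethyl-S-phenylsulfoximine (n-BuLi, THF, −78 °C) is added to the C4 ketone of 5 and of F2 from the face anti to the angular methyl group. This should give two diastereomers that are separated by chromatography: (1S,4aR,8aR)-4a-methyl-1-{[(S)-N-methyl-S-phenylsulfonimidoyl]methyl}-6-[(triisopropylsilyl)oxy]-1,2,3,4,4a,5,8,8a-octahydronaphthalen-1-ol F3 from 5, and (1R,4aS,8aS)-4a-methyl-1-{[(S)-N-methyl-S-phenylsulfonimidoyl]methyl}-6-[(triisopropylsilyl)oxy]-1,2,3,4,4a,5,8,8a-octahydronaphthalen-1-ol F4 from the enantiomer. Thermolysis of F3 in toluene at 110 °C releases the sulfoximine and returns enantiopure 5, where the route is rejoined, while F4 is set aside.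

Step 3. The cis/trans equilibrium may not lie far enough on the trans side, or the base may slowly cleave the silyl enol ether. Fallback that replaces thermodynamic by kinetic control, setting out from 4: Me3SiI/(Me3Si)2NH (CH2Cl2, −20 → 25 °C) gives the thermodynamic, tetrasubstituted trimethylsilyl enol ether (4aR)-4a-methyl-1-[(trimethylsilyl)oxy]-6-[(triisopropylsilyl)oxy]-2,3,4,4a,5,8-hexahydronaphthalene F5 in which C5 is trigonal. MeLi (THF, 0 °C) cleaves only the trimethylsilyl group of F5 and gives the C4–C5 enolate lithium (4aR)-4a-methyl-6-[(triisopropylsilyl)oxy]-2,3,4,4a,5,8-hexahydronaphthalen-1-olate F6 as a solution in THF. Kinetic protonation of F6 at −78 °C with 2,6-di-tert-butyl-4-methylphenol, from the face anti to the C10 methyl group, should give 5, where the route is rejoined.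

Step 11. The Z double bond of the angeloyl group may isomerise to the tigloyl ester during the slow acylation of the hindered alcohol, or the acyl group may be transferred from the wrong carbonyl of 18. Fallback that builds the Z-alkene on the ester instead of transferring it, setting out from 16: esterification of the 3β-hydroxyl with 2-[bis(2,2,2-trifluoroethoxy)phosphoryl]propanoic acid (N,N'-dicyclohexylcarbodiimide, DMAP, CH2Cl2) gives 4α-hydroxy-8-oxo-5α-eudesm-7(11)-en-3β-yl 2-[bis(2,2,2-trifluoroethoxy)phosphoryl]propanoate F7 as a mixture of epimers at the phosphonate carbon. Still–Gennari olefination of F7 with acetaldehyde (KN(SiMe3)2, 18-crown-6, THF, −78 °C; then acetaldehyde) should form the Z-trisubstituted double bond and give 19, where the route is rejoined.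

Further compounds

F1 | step 2 | (4aS,8aR)-4a-methyl-6-[(triisopropylsilyl)oxy]-3,4,4a,5,8,8a-hexahydronaphthalen-1(2H)-one (enantiomer of 4) | C1CC[C@@]2(C)CC(O[Si](C(C)C)(C(C)C)C(C)C)=CC[C@H]2C1=O
F2 | step 2 | (4aS,8aS)-4a-methyl-6-[(triisopropylsilyl)oxy]-3,4,4a,5,8,8a-hexahydronaphthalen-1(2H)-one (enantiomer of 5) | C1CC[C@@]2(C)CC(O[Si](C(C)C)(C(C)C)C(C)C)=CC[C@@H]2C1=O
F3 | step 2 | (1S,4aR,8aR)-4a-methyl-1-{[(S)-N-methyl-S-phenylsulfonimidoyl]methyl}-6-[(triisopropylsilyl)oxy]-1,2,3,4,4a,5,8,8a-octahydronaphthalen-1-ol (β-hydroxy sulfoximine of 5, hydroxyl cis to the C4a methyl) | C1CC[C@]2(C)CC(O[Si](C(C)C)(C(C)C)C(C)C)=CC[C@H]2[C@]1(O)C[S@@](=O)(=NC)c1ccccc1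
F4 | step 2 | (1R,4aS,8aS)-4a-methyl-1-{[(S)-N-methyl-S-phenylsulfonimidoyl]methyl}-6-[(triisopropylsilyl)oxy]-1,2,3,4,4a,5,8,8a-octahydronaphthalen-1-ol (β-hydroxy sulfoximine of F2) | C1CC[C@@]2(C)CC(O[Si](C(C)C)(C(C)C)C(C)C)=CC[C@@H]2[C@@]1(O)C[S@@](=O)(=NC)c1ccccc1
F5 | step 3 | (4aR)-4a-methyl-1-[(trimethylsilyl)oxy]-6-[(triisopropylsilyl)oxy]-2,3,4,4a,5,8-hexahydronaphthalene | C1CC[C@]2(C)CC(O[Si](C(C)C)(C(C)C)C(C)C)=CCC2=C1O[Si](C)(C)C
F6 | step 3 | lithium (4aR)-4a-methyl-6-[(triisopropylsilyl)oxy]-2,3,4,4a,5,8-hexahydronaphthalen-1-olate (C4–C5 lithium enolate) | C1CC[C@]2(C)CC(O[Si](C(C)C)(C(C)C)C(C)C)=CCC2=C1O[Li]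
F7 | step 11 | 4α-hydroxy-8-oxo-5α-eudesm-7(11)-en-3β-yl 2-[bis(2,2,2-trifluoroethoxy)phosphoryl]propanoate | CC(P(=O)(OCC(F)(F)F)OCC(F)(F)F)C(=O)O[C@H]1CC[C@]2(C)CC(=O)C(=C(C)C)C[C@H]2[C@]1(C)O
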